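**Strategy.** Ring A is built rather than bought. Its C1–C2 and C5–C6 bonds are disconnected, so the arene comes from a terminal ynone and a 1,1,3-trioxygenated butadiene. One Diels–Alder/aromatisation operation closes ring A and installs its whole substitution pattern: the key step exploits the fact that ring A carries the acyl carbon at C1 and oxygen at C2 and C4, and it delivers O-2 as a methyl ether and O-4 as a free phenol. The precursor is the (R)-α-silyloxy ethynyl ketone made from D-tyrosine, with the ring-B phenol and the C-α hydroxyl both masked as triisopropylsilyl ethers; the only stereocenter is bought and never touched.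

Key step: step 7

Remarks on the chemistry (assumptions and design choices):
- Locants: ring A is the resorcinol ring (C1 acyl-bearing, C2 and C4 oxygenated), ring B is the 4-hydroxyphenyl ring, and C-α is the carbinol carbon between the ketone and the benzylic CH2.
- The target is R at C-α. D-tyrosine is R, and its diazotisation is assumed to proceed with the usual net retention.
- Both hydroxyls are carried as triisopropylsilyl ethers. A smaller phenolic silyl ether would be at risk from carbonate and phenoxide in step 9 and from BCl3/HCl in step 8; the triisopropylsilyl ethers should withstand both and still leave with fluoride in one operation.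
- The amide is made before silylation, so no silyl ester has to be cleaved selectively.
- The terminal ynone is released by inverse acidic quench, so the liberated N,O-dimethylhydroxylamine is protonated before it can add to the ynone.

**Route**

Step 1
Reactants: 1 D-tyrosine
Product: 4 (R)-2-hydroxy-3-(4-hydroxyphenyl)propanoic acid, via diazonium carboxylate 2 (not isolated), via α-lactone 3 (not isolated)
Conditions: NaNO2, 1 M aq. H2SO4, 0 °C → rt
Reagents that add atoms: water, O
Why: Diazotisation of the α-amino acid (deaminative hydroxylation) runs through diazonium 2 and α-lactone 3, and the two successive inversions return oxygen to the face that nitrogen occupied, so C-α stays R and no new stereocenter is created.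

Step 2
Reactants: 4 (R)-2-hydroxy-3-(4-hydroxyphenyl)propanoic acid
Product: 6 (R)-2-hydroxy-3-(4-hydroxyphenyl)-N-methoxy-N-methylpropanamide, via O-acylisourea 5 (not isolated)
Conditions: MeNHOMe·HCl, EDC·HCl, N-methylmorpholine, CH2Cl2/DMF, −10 °C → rt
Reagents that add atoms: N,O-dimethylhydroxylamine hydrochloride, CNOC.Cl
Why: Carbodiimide amide coupling, in which O-acylisourea 5 is intercepted by the α-effect amine far faster than by the phenol or the secondary alcohol, and an α-hydroxy acid has no oxazolone pathway, so C-α should not racemise.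

Step 3
Reactants: 6 (R)-2-hydroxy-3-(4-hydroxyphenyl)-N-methoxy-N-methylpropanamide
Product: 7 (R)-N-methoxy-N-methyl-2-(triisopropylsilyloxy)-3-[4-(triisopropylsilyloxy)phenyl]propanamide
Conditions: TIPSOTf (2.5 equiv), 2,6-lutidine, CH2Cl2, 0 °C → rt
Reagents that add atoms: triisopropylsilyl trifluoromethanesulfonate, CC(C)[Si](C(C)C)(C(C)C)OS(=O)(=O)C(F)(F)F
Why: Silyl triflate silylation with a hindered pyridine base should convert both the phenol and the secondary alcohol into triisopropylsilyl ethers without affecting the amide or C-α.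

Step 4
Reactants: 7 (R)-N-methoxy-N-methyl-2-(triisopropylsilyloxy)-3-[4-(triisopropylsilyloxy)phenyl]propanamide; 8 ethynylmagnesium bromide
Product: 10 (R)-4-(triisopropylsilyloxy)-5-[4-(triisopropylsilyloxy)phenyl]pent-1-yn-3-one, via magnesium hemiaminal chelate 9 (not isolated)
Conditions: THF, −20 → 0 °C; inverse quench into cold 1 M aq. HCl
Reagents that add atoms: none
Why: Weinreb ketone synthesis, in which the acetylide adds once to give chelated tetrahedral adduct 9 that collapses only on the acidic quench, and the weakly basic acetylide should not deprotonate C-α.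

Step 5
Reactants: 11 ketene dimethyl acetal (1,1-dimethoxyethene); 12 acetyl chloride
Product: 13 4,4-dimethoxybut-3-en-2-one
Conditions: Et3N, Et2O, 0 °C → rt
Reagents that add atoms: none
Why: C-Acylation of an electron-rich ketene acetal by an acid chloride (enol-ether acylation), with the amine taking up HCl, should give the β,β-dimethoxy enone.

Step 6
Reactants: 13 4,4-dimethoxybut-3-en-2-one
Product: 14 1,1-dimethoxy-3-(trimethylsilyloxy)buta-1,3-diene
Conditions: TMSCl, Et3N, ZnCl2 (cat.), toluene, rt → 40 °C
Reagents that add atoms: chlorotrimethylsilane, C[Si](C)(C)Cl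
Why: Soft enolisation and O-silylation (silyl enol ether formation) at the methyl group, the only enolisable position, should give the 2-silyloxydiene, to be distilled and used with exclusion of moisture.

Step 7
Reactants: 10 (R)-4-(triisopropylsilyloxy)-5-[4-(triisopropylsilyloxy)phenyl]pent-1-yn-3-one; 14 1,1-dimethoxy-3-(trimethylsilyloxy)buta-1,3-diene
Product: 17 (R)-1-(4-hydroxy-2-methoxyphenyl)-2-(triisopropylsilyloxy)-3-[4-(triisopropylsilyloxy)phenyl]propan-1-one, via cyclohexa-1,4-diene cycloadduct 15 (not isolated), via aryl trimethylsilyl ether 16 (not isolated)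
Conditions: 14 (2 equiv), toluene, 0 °C → rt (60 °C if needed); then 0.1 M aq. HCl, THF, 0 °C
Reagents that add atoms: none
Why: Diene 14 (high-lying HOMO) and ynone 10 (low-lying LUMO) should undergo a normal-electron-demand [4+2] cycloaddition in which the C5–C6 bond runs ahead of the C1–C2 bond, giving 15; 1,4-elimination of methanol across the ring then aromatises it to 16, and the aryl trimethylsilyl ether is hydrolysed on the mild acidic work-up. The closest known reaction type is the Diels–Alder benzannulation of 1,1-dialkoxy-3-silyloxybutadienes with acetylenic ketones and esters, which gives resorcinol monomethyl ethers. Ring A is closed by the intermolecular cycloaddition itself, both σ bonds forming in one suprafacial event, so no separate cyclisation mode has to be favoured. No stereocenter is created, and the neutral conditions should leave the existing R center at C-α un-enolised. The step needs regioselectivity, which the substrates secure: the largest HOMO coefficient lies on the unsubstituted CH2 terminus of 14 and the largest LUMO coefficient on the terminal β carbon of 10, so the ketal carbon ends up next to the acyl-bearing carbon and ring A emerges with OMe at C2 and OH at C4. Chemoselectivity follows because the ynone is the only electron-poor π system and the silyl ethers are inert.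

Step 8
Reactants: 17 (R)-1-(4-hydroxy-2-methoxyphenyl)-2-(triisopropylsilyloxy)-3-[4-(triisopropylsilyloxy)phenyl]propan-1-one
Product: 19 (R)-1-(2,4-dihydroxyphenyl)-2-(triisopropylsilyloxy)-3-[4-(triisopropylsilyloxy)phenyl]propan-1-one, via bis(dichloroboryl) ether 18 (not isolated)
Conditions: BCl3 (2.5 equiv), CH2Cl2, −78 → 0 °C; then H2O
Reagents that add atoms: none
Why: Chelation-directed aryl methyl ether cleavage, in which BCl3 first borylates the free 4-OH and then binds between the ketone oxygen and the ortho methoxy oxygen so that chloride removes the methyl group at low temperature (18), while the hindered silyl ethers and C-α should be left alone.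

Step 9
Reactants: 19 (R)-1-(2,4-dihydroxyphenyl)-2-(triisopropylsilyloxy)-3-[4-(triisopropylsilyloxy)phenyl]propan-1-one; 20 geranyl bromide
Product: 21 (R)-1-{4-[(2E)-3,7-dimethylocta-2,6-dien-1-yloxy]-2-hydroxyphenyl}-2-(triisopropylsilyloxy)-3-[4-(triisopropylsilyloxy)phenyl]propan-1-one
Conditions: K2CO3 (1.1 equiv), 20 (1.05 equiv), acetone, rt → 40 °C
Reagents that add atoms: none
Why: Williamson etherification, selective because the 4-OH (para to the ketone, not hydrogen-bonded) is the more acidic and more nucleophilic phenol while the 2-OH is held in a hydrogen bond to the carbonyl, so the allylic bromide should react at O-4 by SN2 with the E olefin unchanged.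

Step 10
Reactants: 21 (R)-1-{4-[(2E)-3,7-dimethylocta-2,6-dien-1-yloxy]-2-hydroxyphenyl}-2-(triisopropylsilyloxy)-3-[4-(triisopropylsilyloxy)phenyl]propan-1-one
Product: 22 (R)-1-{4-[(2E)-3,7-dimethylocta-2,6-dien-1-yloxy]-2-hydroxyphenyl}-2-hydroxy-3-(4-hydroxyphenyl)propan-1-one (CNP0159413.1)
Conditions: TBAF, AcOH (1:1), THF, 0 °C → rt
Reagents that add atoms: none
Why: Fluoride-mediated desilylation, buffered with acetic acid so that the α-hydroxy ketone is not enolised and the allylic aryl ether is not ionised, should free the ring-B phenol and the C-α hydroxyl and give the target with its R configuration intact.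

**Compound list**

1 | D-tyrosine | N[C@H](Cc1ccc(O)cc1)C(=O)O | starting material
2 | (R)-2-diazonio-3-(4-hydroxyphenyl)propanoate | N#[N+][C@H](Cc1ccc(O)cc1)C(=O)[O-] | intermediate
3 | (S)-3-(4-hydroxybenzyl)oxiran-2-one | O=C1O[C@H]1Cc1ccc(O)cc1 | intermediate
4 | (R)-2-hydroxy-3-(4-hydroxyphenyl)propanoic acid | O[C@H](Cc1ccc(O)cc1)C(=O)O | intermediate
5 | O-acylisourea from 4 and EDC | CCN=C(NCCCN(C)C)OC(=O)[C@H](O)Cc1ccc(O)cc1 | intermediate
6 | (R)-2-hydroxy-3-(4-hydroxyphenyl)-N-methoxy-N-methylpropanamide | CON(C)C(=O)[C@H](O)Cc1ccc(O)cc1 | intermediate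
7 | (R)-N-methoxy-N-methyl-2-(triisopropylsilyloxy)-3-[4-(triisopropylsilyloxy)phenyl]propanamide | CON(C)C(=O)[C@H](O[Si](C(C)C)(C(C)C)C(C)C)Cc1ccc(O[Si](C(C)C)(C(C)C)C(C)C)cc1 | intermediate
8 | ethynylmagnesium bromide | C#C[Mg]Br | starting material
9 | bromomagnesium alkoxide of the tetrahedral adduct, (4R)-3-[methoxy(methyl)amino]-4-(triisopropylsilyloxy)-5-[4-(triisopropylsilyloxy)phenyl]pent-1-yn-3-olate (both C-3 epimers) | C#CC(O[Mg]Br)(N(C)OC)[C@H](O[Si](C(C)C)(C(C)C)C(C)C)Cc1ccc(O[Si](C(C)C)(C(C)C)C(C)C)cc1 | intermediate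
10 | (R)-4-(triisopropylsilyloxy)-5-[4-(triisopropylsilyloxy)phenyl]pent-1-yn-3-one | C#CC(=O)[C@H](O[Si](C(C)C)(C(C)C)C(C)C)Cc1ccc(O[Si](C(C)C)(C(C)C)C(C)C)cc1 | intermediate
11 | ketene dimethyl acetal (1,1-dimethoxyethene) | C=C(OC)OC | starting material
12 | acetyl chloride | CC(=O)Cl | starting material
13 | 4,4-dimethoxybut-3-en-2-one | CC(=O)C=C(OC)OC | intermediate
14 | 1,1-dimethoxy-3-(trimethylsilyloxy)buta-1,3-diene | COC(OC)=CC(=C)O[Si](C)(C)C | intermediate
15 | (R)-1-[6,6-dimethoxy-4-(trimethylsilyloxy)cyclohexa-1,4-dien-1-yl]-2-(triisopropylsilyloxy)-3-[4-(triisopropylsilyloxy)phenyl]propan-1-one | COC1(OC)C=C(O[Si](C)(C)C)CC=C1C(=O)[C@H](O[Si](C(C)C)(C(C)C)C(C)C)Cc1ccc(O[Si](C(C)C)(C(C)C)C(C)C)cc1 | intermediate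
16 | (R)-1-[2-methoxy-4-(trimethylsilyloxy)phenyl]-2-(triisopropylsilyloxy)-3-[4-(triisopropylsilyloxy)phenyl]propan-1-one | COc1cc(O[Si](C)(C)C)ccc1C(=O)[C@H](O[Si](C(C)C)(C(C)C)C(C)C)Cc1ccc(O[Si](C(C)C)(C(C)C)C(C)C)cc1 | intermediate
17 | (R)-1-(4-hydroxy-2-methoxyphenyl)-2-(triisopropylsilyloxy)-3-[4-(triisopropylsilyloxy)phenyl]propan-1-one | COc1cc(O)ccc1C(=O)[C@H](O[Si](C(C)C)(C(C)C)C(C)C)Cc1ccc(O[Si](C(C)C)(C(C)C)C(C)C)cc1 | intermediate
18 | (R)-1-[2,4-bis(dichloroboryloxy)phenyl]-2-(triisopropylsilyloxy)-3-[4-(triisopropylsilyloxy)phenyl]propan-1-one | ClB(Cl)Oc1ccc(C(=O)[C@H](O[Si](C(C)C)(C(C)C)C(C)C)Cc2ccc(O[Si](C(C)C)(C(C)C)C(C)C)cc2)c(OB(Cl)Cl)c1 | intermediate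
19 | (R)-1-(2,4-dihydroxyphenyl)-2-(triisopropylsilyloxy)-3-[4-(triisopropylsilyloxy)phenyl]propan-1-one | Oc1ccc(C(=O)[C@H](O[Si](C(C)C)(C(C)C)C(C)C)Cc2ccc(O[Si](C(C)C)(C(C)C)C(C)C)cc2)c(O)c1 | intermediate
20 | geranyl bromide, (2E)-1-bromo-3,7-dimethylocta-2,6-diene | CC(C)=CCC/C(C)=C/CBr | starting material
21 | (R)-1-{4-[(2E)-3,7-dimethylocta-2,6-dien-1-yloxy]-2-hydroxyphenyl}-2-(triisopropylsilyloxy)-3-[4-(triisopropylsilyloxy)phenyl]propan-1-one | CC(C)=CCC/C(C)=C/COc1ccc(C(=O)[C@H](O[Si](C(C)C)(C(C)C)C(C)C)Cc2ccc(O[Si](C(C)C)(C(C)C)C(C)C)cc2)c(O)c1 | intermediate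
22 | (R)-1-{4-[(2E)-3,7-dimethylocta-2,6-dien-1-yloxy]-2-hydroxyphenyl}-2-hydroxy-3-(4-hydroxyphenyl)propan-1-one | CC(C)=CCC/C(C)=C/COc1ccc(C(=O)[C@H](O)Cc2ccc(O)cc2)c(O)c1 | target

**Step count.** Total: 10 steps. Longest linear sequence: 8 steps (steps 1–4, then 7–10); steps 5–6 make the diene in a two-step side branch.

**Steps most likely to fail, with fallbacks**

Step 7. The diene may be desilylated or hydrolysed before it reacts, or the components may stop at an open-chain conjugate adduct that neither closes nor aromatises cleanly. The fallback gives up the cycloaddition and brings ring A in intact; it sets out from 7 and returns at 19. 4-Bromoresorcinol would be dibenzylated (benzyl bromide, K2CO3, DMF) to 1-bromo-2,4-bis(benzyloxy)benzene F1. Bromine–lithium exchange (n-BuLi, THF, −78 °C) would give [2,4-bis(benzyloxy)phenyl]lithium F2, which adds to 7 to form the lithium alkoxide of the tetrahedral adduct F3. Acidic quench would release (R)-1-[2,4-bis(benzyloxy)phenyl]-2-(triisopropylsilyloxy)-3-[4-(triisopropylsilyloxy)phenyl]propan-1-one F4. Hydrogenolysis of both benzyl ethers (H2, Pd/C, EtOAc), done before any olefin is present, would then give 19.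

Step 8. The Lewis acid and the HCl it releases may strip a silyl ether, or the ether cleavage may stall with the free 4-OH consuming the reagent. The fallback removes the methyl ether from the plan; it sets out from 10 and returns at 19. Ynone 10 would be combined in toluene with commercial 1-methoxy-1,3-bis(trimethylsilyloxy)buta-1,3-diene (COC(O[Si](C)(C)C)=CC(=C)O[Si](C)(C)C). The cycloadduct (R)-1-[6-methoxy-4,6-bis(trimethylsilyloxy)cyclohexa-1,4-dien-1-yl]-2-(triisopropylsilyloxy)-3-[4-(triisopropylsilyloxy)phenyl]propan-1-one F5 is expected to aromatise by loss of methanol, as mixed silyl methyl ketene acetal dienes do. This would give (R)-1-[2,4-bis(trimethylsilyloxy)phenyl]-2-(triisopropylsilyloxy)-3-[4-(triisopropylsilyloxy)phenyl]propan-1-one F6, whose two aryl trimethylsilyl ethers hydrolyse on mild acidic work-up to 19.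

Step 10. Cleavage of the hindered secondary silyl ether may be sluggish, and forcing it may enolise the α-hydroxy ketone (racemisation) or, under acid, ionise the allylic aryl ether. The fallback changes the order of events; it sets out from 19 and returns at 22. Both silyl ethers would be removed first with aqueous HF in MeCN, which is acidic and non-enolising and meets no allylic ether at that stage, to give (R)-1-(2,4-dihydroxyphenyl)-2-hydroxy-3-(4-hydroxyphenyl)propan-1-one F7. Alkylation with 20 and one equivalent of KHCO3 in acetone/DMF at rt should then go to the most acidic phenol, the 4-OH para to the ketone, in preference to the ring-B phenol, the hydrogen-bonded 2-OH and the secondary alcohol, giving 22 directly.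

**Further compounds**

F1 | step 7 | 1-bromo-2,4-bis(benzyloxy)benzene | Brc1ccc(OCc2ccccc2)cc1OCc1ccccc1
F2 | step 7 | [2,4-bis(benzyloxy)phenyl]lithium | [Li]c1ccc(OCc2ccccc2)cc1OCc1ccccc1
F3 | step 7 | lithium alkoxide of the tetrahedral adduct of F2 and 7 (both epimers at the carbinol carbon) | [Li]OC(c1ccc(OCc2ccccc2)cc1OCc1ccccc1)(N(C)OC)[C@H](O[Si](C(C)C)(C(C)C)C(C)C)Cc1ccc(O[Si](C(C)C)(C(C)C)C(C)C)cc1
F4 | step 7 | (R)-1-[2,4-bis(benzyloxy)phenyl]-2-(triisopropylsilyloxy)-3-[4-(triisopropylsilyloxy)phenyl]propan-1-one | O=C(c1ccc(OCc2ccccc2)cc1OCc1ccccc1)[C@H](O[Si](C(C)C)(C(C)C)C(C)C)Cc1ccc(O[Si](C(C)C)(C(C)C)C(C)C)cc1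
F5 | step 8 | (R)-1-[6-methoxy-4,6-bis(trimethylsilyloxy)cyclohexa-1,4-dien-1-yl]-2-(triisopropylsilyloxy)-3-[4-(triisopropylsilyloxy)phenyl]propan-1-one | COC1(O[Si](C)(C)C)C=C(O[Si](C)(C)C)CC=C1C(=O)[C@H](O[Si](C(C)C)(C(C)C)C(C)C)Cc1ccc(O[Si](C(C)C)(C(C)C)C(C)C)cc1
F6 | step 8 | (R)-1-[2,4-bis(trimethylsilyloxy)phenyl]-2-(triisopropylsilyloxy)-3-[4-(triisopropylsilyloxy)phenyl]propan-1-one | C[Si](C)(C)Oc1ccc(C(=O)[C@H](O[Si](C(C)C)(C(C)C)C(C)C)Cc2ccc(O[Si](C(C)C)(C(C)C)C(C)C)cc2)c(O[Si](C)(C)C)c1
F7 | step 10 | (R)-1-(2,4-dihydroxyphenyl)-2-hydroxy-3-(4-hydroxyphenyl)propan-1-one | O=C(c1ccc(O)cc1O)[C@H](O)Cc1ccc(O)cc1
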